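**Retrosynthetic overview**

1. Rings are lettered A to E from the 2,4,6-trihydroxyphenoxy end; in each ring C1 is the O-bearing carbon between two CH and C4 the O-bearing carbon between C3 and C5. The strategy rests on the ether carbon C4 of rings A to D, which lies between C3–OH and C5–OH: these eight hydroxyls are carried as acetyl groups, which first activate each C4–F for SNAr and are then converted into C–O bonds.
2. Target 21 ⇐ octaphenol tetramethyl ether 20 (BBr3) ⇐ octaacetate 19 (methanolysis) ⇐ octaketone 18 by an eightfold Baeyer–Villiger oxidation (C3–O and C5–O of rings A, B, C, D).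
3. 18 ⇐ four SNAr etherifications at C4 of rings A, B, C, D in that order. Rings B to D all come from one phenol 8, whose own C4–F is flanked by carbinols (latent acetyls) and is switched on by Dess–Martin oxidation after each coupling; ring E (3,4,5-trimethoxyphenol) is added last.
4. 8 and the ring A fluoride 10 ⇐ 4-fluorophenol by two fluorine-directed ortho-lithiation/acetaldehyde additions. No ring is formed at any stage; all five benzene rings are bought.

Key step: step 14

Remark: the target has no stereocentre; the carbinol carbons of 4, 7, 8, 9, 11, 13 and 15 are carried as stereoisomer mixtures (SMILES without descriptors) because every one of them is later oxidised to a ketone.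

**Route**

Step 1
Reactants: 1 4-fluorophenol
Product: 2 (4-fluorophenoxy)triisopropylsilane
Conditions: TIPSCl, imidazole, DMF, rt
Reagents that add atoms: chlorotriisopropylsilane, CC(C)[Si](Cl)(C(C)C)C(C)C
Why: Silylation of a phenol; the bulky silyl ether tolerates alkyllithiums and screens its own ortho positions, so fluorine is left as the only director in the metalations that follow.

Step 2
Reactants: 2 (4-fluorophenoxy)triisopropylsilane
Product: 4 1-[2-fluoro-5-(triisopropylsilyloxy)phenyl]ethanol (racemic), via aryllithium 3 (not isolated)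
Conditions: s-BuLi, TMEDA, THF, −78 °C; MeCHO, −78 °C; aq NH4Cl
Reagents that add atoms: acetaldehyde, CC=O; sec-butyllithium, CCC(C)[Li] (lithium of 3 only)
Why: Fluorine-directed ortho-lithiation (directed ortho-metalation), held below the temperature of LiF loss, followed by 1,2-addition of the aryllithium to acetaldehyde; the carbinol centre forms racemic and is erased on later oxidation.

Step 3
Reactants: 4 1-[2-fluoro-5-(triisopropylsilyloxy)phenyl]ethanol
Product: 7 1,1'-[2-fluoro-5-(triisopropylsilyloxy)-1,3-phenylene]diethanol (meso/racemic mixture), via lithium alkoxide 5 (not isolated), via O,C-dilithio species 6 (not isolated)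
Conditions: s-BuLi (2.3 equiv), TMEDA, THF, −78 °C; MeCHO, −78 °C; aq NH4Cl
Reagents that add atoms: acetaldehyde, CC=O; sec-butyllithium, CCC(C)[Li] (lithium of 5 and 6 only)
Why: The first equivalent of base forms the alkoxide (which also shields the benzylic C–H), the second carries out a fluorine-directed ortho-lithiation at the only remaining position next to fluorine (both positions next to OTIPS are screened), and addition to acetaldehyde gives the diol as a diastereomer mixture that converges on oxidation.

Step 4
Reactants: 7 1,1'-[2-fluoro-5-(triisopropylsilyloxy)-1,3-phenylene]diethanol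
Product: 8 4-fluoro-3,5-bis(1-hydroxyethyl)phenol
Conditions: TBAF, AcOH, THF, 0 °C
Reagents that add atoms: none
Why: Fluoride-induced cleavage of the aryl silyl ether, buffered with acetic acid; the C–F bond flanked by two carbinols is unactivated and inert.

Step 5
Reactants: 8 4-fluoro-3,5-bis(1-hydroxyethyl)phenol
Product: 9 1,1'-(2-fluoro-5-methoxy-1,3-phenylene)diethanol
Conditions: MeI, K2CO3, acetone, rt
Reagents that add atoms: iodomethane, CI
Why: Williamson etherification; K2CO3 deprotonates only the phenol, so the two secondary alcohols stay free.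

Step 6
Reactants: 9 1,1'-(2-fluoro-5-methoxy-1,3-phenylene)diethanol
Product: 10 1,1'-(2-fluoro-5-methoxy-1,3-phenylene)diethanone (ring A fluoride)
Conditions: Dess–Martin periodinane, CH2Cl2, rt
Reagents that add atoms: none
Why: Dess–Martin oxidation of both secondary benzylic alcohols under neutral conditions that leave the now doubly ortho-activated C–F bond untouched.

Step 7
Reactants: 8 4-fluoro-3,5-bis(1-hydroxyethyl)phenol; 10 1,1'-(2-fluoro-5-methoxy-1,3-phenylene)diethanone
Product: 11 1,1'-{2-[4-fluoro-3,5-bis(1-hydroxyethyl)phenoxy]-5-methoxy-1,3-phenylene}diethanone (ring A–B diol fluoride)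
Conditions: K2CO3, DMF, 70 °C, Ar
Reagents that add atoms: none
Why: SNAr in which the phenoxide of 8 adds at C4 of ring A to a Meisenheimer adduct stabilised by the two ortho acetyl groups and fluoride leaves; the C–F bond of 8 is flanked by carbinols, so neither 8 nor the product can react a second time, and the secondary alcohols are not deprotonated by carbonate.

Step 8
Reactants: 11 ring A–B diol fluoride
Product: 12 1,1'-[2-(3,5-diacetyl-4-fluorophenoxy)-5-methoxy-1,3-phenylene]diethanone (ring A–B tetraketone fluoride)
Conditions: Dess–Martin periodinane, CH2Cl2, rt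
Reagents that add atoms: none
Why: Dess–Martin oxidation of the two carbinols of ring B to acetyl groups, which switches on C4–F of ring B for the next substitution.

Step 9
Reactants: 8 4-fluoro-3,5-bis(1-hydroxyethyl)phenol; 12 ring A–B tetraketone fluoride
Product: 13 ring A–B–C tetraketone diol fluoride (acetyl on C3 and C5 of rings A and B; ring C carries 1-hydroxyethyl on C3 and C5 and F on C4)
Conditions: K2CO3, DMF, 70 °C, Ar
Reagents that add atoms: none
Why: SNAr at C4 of ring B, doubly ortho-acyl-activated and para to an electron-poor aryloxy group; the ring A ether carbon is equally activated but bears the far poorer aryloxide leaving group, so substitution occurs at C–F only.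

Step 10
Reactants: 13 ring A–B–C tetraketone diol fluoride
Product: 14 ring A–B–C hexaketone fluoride (acetyl on C3 and C5 of rings A, B and C; F on C4 of ring C)
Conditions: Dess–Martin periodinane, CH2Cl2, rt
Reagents that add atoms: none
Why: Dess–Martin oxidation of the two carbinols of ring C, again unmasking the activating acetyl pair.

Step 11
Reactants: 8 4-fluoro-3,5-bis(1-hydroxyethyl)phenol; 14 ring A–B–C hexaketone fluoride
Product: 15 ring A–B–C–D hexaketone diol fluoride (acetyl on C3 and C5 of rings A, B and C; ring D carries 1-hydroxyethyl on C3 and C5 and F on C4)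
Conditions: K2CO3, DMF, 70 °C, Ar
Reagents that add atoms: none
Why: SNAr at C4 of ring C on the same grounds as step 9; the nucleophile stays the small, unhindered phenoxide of 8 in every round.

Step 12
Reactants: 15 ring A–B–C–D hexaketone diol fluoride
Product: 16 ring A–B–C–D octaketone fluoride (acetyl on C3 and C5 of rings A to D; F on C4 of ring D)
Conditions: Dess–Martin periodinane, CH2Cl2, rt
Reagents that add atoms: none
Why: Dess–Martin oxidation of the two carbinols of ring D; nothing else in the molecule is oxidisable by the periodinane.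

Step 13
Reactants: 17 3,4,5-trimethoxyphenol; 16 ring A–B–C–D octaketone fluoride
Product: 18 octaketone pentamer (acetyl on C3 and C5 of rings A to D; OMe on C1 of ring A and on C3, C4, C5 of ring E)
Conditions: K2CO3, DMF, 60 °C, Ar
Reagents that add atoms: none
Why: SNAr of the electron-rich phenoxide at C4–F of ring D, where fluoride is displaced far faster than the aryloxides at the internal activated ether carbons; adding ring E last exposes this oxidation-prone ring to a single step before the key oxidation.

Step 14
Reactants: 18 octaketone pentamer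
Product: 19 octaacetate pentamer (acetoxy on C3 and C5 of rings A to D)
Conditions: mCPBA (24 equiv), Na2HPO4, CH2Cl2, 0 → 40 °C, dark
Reagents that add atoms: meta-chloroperoxybenzoic acid, OOC(=O)c1cccc(Cl)c1
Why: Proposed new method: each acetyl group, twisted out of conjugation by the neighbouring aryloxy group, adds the peracid to a Criegee adduct, and the aryl group migrates to oxygen with loss of 3-chlorobenzoic acid because the lone pair of the ortho C4 ether oxygen stabilises the electron-poor ipso carbon, which a methyl group cannot match. Eight such migrations should form every C3–O and C5–O bond of rings A to D in one operation; the closest known reaction type is the Baeyer–Villiger oxidation of ortho-alkoxy and ortho-aryloxy acetophenones to aryl acetates, known for one or two ketones in a molecule but not for eight. No ring is closed and no stereocentre is formed. The step needs aryl-over-methyl migration at all eight sites; the ortho ether oxygen present at every acetyl group secures it, and each acetoxy group formed is a weaker acceptor than the acetyl it replaces, so the second oxidation on a ring is easier than the first. It also needs ring E to be spared: the phosphate buffer removes the acid that would promote arene hydroxylation, and the ring E ether oxygen is shared with ring D, which keeps electron-withdrawing groups at C3 and C5 throughout. Rings A to D stay deactivated as acetyl and then acetoxy derivatives.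

Step 15
Reactants: 19 octaacetate pentamer
Product: 20 octaphenol tetramethyl ether (OH on C3 and C5 of rings A to D; OMe on C1 of ring A and on C3, C4, C5 of ring E)
Conditions: HCl (1.25 M in MeOH), THF, 40 °C, Ar, degassed
Reagents that add atoms: none
Why: Acid-catalysed transesterification (methanolysis) of the aryl acetates; the non-basic medium never forms the air-sensitive polyphenolate, and aryl methyl ethers and diaryl ethers are inert.

Step 16
Reactants: 20 octaphenol tetramethyl ether
Product: 21 target CNP0308003.0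
Conditions: BBr3 (excess), CH2Cl2, −78 °C → rt, Ar; then H2O
Reagents that add atoms: none
Why: BBr3 demethylation of the four aryl methyl ethers (Lewis acid complexation, bromide attack at methyl); the diaryl ether oxygens carry no sp3 carbon and survive, and the free phenols are held as borates until hydrolysis, hence the excess reagent.

**Compound list**

1 | 4-fluorophenol | Oc1ccc(F)cc1 | starting material
2 | (4-fluorophenoxy)triisopropylsilane | CC(C)[Si](Oc1ccc(F)cc1)(C(C)C)C(C)C | intermediate
3 | [2-fluoro-5-(triisopropylsilyloxy)phenyl]lithium (formed in the flask, step 2) | [Li]c1cc(O[Si](C(C)C)(C(C)C)C(C)C)ccc1F | intermediate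
4 | 1-[2-fluoro-5-(triisopropylsilyloxy)phenyl]ethanol (racemic) | CC(O)c1cc(O[Si](C(C)C)(C(C)C)C(C)C)ccc1F | intermediate
5 | lithium 1-[2-fluoro-5-(triisopropylsilyloxy)phenyl]ethoxide (formed in the flask, step 3) | CC(O[Li])c1cc(O[Si](C(C)C)(C(C)C)C(C)C)ccc1F | intermediate
6 | lithium 1-[2-fluoro-3-lithio-5-(triisopropylsilyloxy)phenyl]ethoxide (formed in the flask, step 3) | CC(O[Li])c1cc(O[Si](C(C)C)(C(C)C)C(C)C)cc([Li])c1F | intermediate
7 | 1,1'-[2-fluoro-5-(triisopropylsilyloxy)-1,3-phenylene]diethanol (meso/racemic mixture) | CC(O)c1cc(O[Si](C(C)C)(C(C)C)C(C)C)cc(C(C)O)c1F | intermediate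
8 | 4-fluoro-3,5-bis(1-hydroxyethyl)phenol (meso/racemic mixture) | CC(O)c1cc(O)cc(C(C)O)c1F | intermediate
9 | 1,1'-(2-fluoro-5-methoxy-1,3-phenylene)diethanol (meso/racemic mixture) | COc1cc(C(C)O)c(F)c(C(C)O)c1 | intermediate
10 | 1,1'-(2-fluoro-5-methoxy-1,3-phenylene)diethanone | COc1cc(C(C)=O)c(F)c(C(C)=O)c1 | intermediate
11 | 1,1'-{2-[4-fluoro-3,5-bis(1-hydroxyethyl)phenoxy]-5-methoxy-1,3-phenylene}diethanone (diastereomer mixture) | COc1cc(C(C)=O)c(Oc2cc(C(C)O)c(F)c(C(C)O)c2)c(C(C)=O)c1 | intermediate
12 | 1,1'-[2-(3,5-diacetyl-4-fluorophenoxy)-5-methoxy-1,3-phenylene]diethanone | COc1cc(C(C)=O)c(Oc2cc(C(C)=O)c(F)c(C(C)=O)c2)c(C(C)=O)c1 | intermediate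
13 | ring A–B–C tetraketone diol fluoride (diastereomer mixture) | COc1cc(C(C)=O)c(Oc2cc(C(C)=O)c(Oc3cc(C(C)O)c(F)c(C(C)O)c3)c(C(C)=O)c2)c(C(C)=O)c1 | intermediate
14 | ring A–B–C hexaketone fluoride | COc1cc(C(C)=O)c(Oc2cc(C(C)=O)c(Oc3cc(C(C)=O)c(F)c(C(C)=O)c3)c(C(C)=O)c2)c(C(C)=O)c1 | intermediate
15 | ring A–B–C–D hexaketone diol fluoride (diastereomer mixture) | COc1cc(C(C)=O)c(Oc2cc(C(C)=O)c(Oc3cc(C(C)=O)c(Oc4cc(C(C)O)c(F)c(C(C)O)c4)c(C(C)=O)c3)c(C(C)=O)c2)c(C(C)=O)c1 | intermediate
16 | ring A–B–C–D octaketone fluoride | COc1cc(C(C)=O)c(Oc2cc(C(C)=O)c(Oc3cc(C(C)=O)c(Oc4cc(C(C)=O)c(F)c(C(C)=O)c4)c(C(C)=O)c3)c(C(C)=O)c2)c(C(C)=O)c1 | intermediate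
17 | 3,4,5-trimethoxyphenol | COc1cc(O)cc(OC)c1OC | starting material
18 | octaketone pentamer | COc1cc(C(C)=O)c(Oc2cc(C(C)=O)c(Oc3cc(C(C)=O)c(Oc4cc(C(C)=O)c(Oc5cc(OC)c(OC)c(OC)c5)c(C(C)=O)c4)c(C(C)=O)c3)c(C(C)=O)c2)c(C(C)=O)c1 | intermediate
19 | octaacetate pentamer | COc1cc(OC(C)=O)c(Oc2cc(OC(C)=O)c(Oc3cc(OC(C)=O)c(Oc4cc(OC(C)=O)c(Oc5cc(OC)c(OC)c(OC)c5)c(OC(C)=O)c4)c(OC(C)=O)c3)c(OC(C)=O)c2)c(OC(C)=O)c1 | intermediate
20 | octaphenol tetramethyl ether | COc1cc(O)c(Oc2cc(O)c(Oc3cc(O)c(Oc4cc(O)c(Oc5cc(OC)c(OC)c(OC)c5)c(O)c4)c(O)c3)c(O)c2)c(O)c1 | intermediate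
21 | CNP0308003.0 | Oc1cc(O)c(Oc2cc(O)c(Oc3cc(O)c(Oc4cc(O)c(Oc5cc(O)c(O)c(O)c5)c(O)c4)c(O)c3)c(O)c2)c(O)c1 | target

**Totals**

Total step count: 16. Longest linear sequence: 16 steps (4-fluorophenol to 21 through 10; the branch through 8 joins at steps 7, 9 and 11).

**Steps most likely to fail**

1. Step 14. The eight oxidations may progress unevenly: stalling at partly oxidised stages as acetoxy groups crowd the chain, or methyl instead of aryl migration at an acetyl group whose ring still holds a second acetyl. The excess peracid may also hydroxylate the electron-rich ring E. The fallback uses only Baeyer–Villiger oxidations of the two acetyl groups of one ring at a time, a known operation, interleaved with chain growth; it sets out from 11 and comes back to the route at 21.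
   - Ring A: 11 is oxidised with mCPBA/Na2HPO4 (the carbinols of ring B are inert to peracid) to the ring A diacetate F1. K2CO3 and MeI in MeOH under argon exchange the acetates for methyl ethers (only phenoxides are alkylated) to give the trimethoxyphenyl diol fluoride F2. Dess–Martin periodinane gives the diketone fluoride F3, and SNAr with 8 (K2CO3, DMF) gives the trimer diol F4.
   - Ring B: the same four operations give the ring B diacetate F5, the dimethyl ether F6, the diketone fluoride F7 and the tetramer diol F8.
   - Ring C: they give the ring C diacetate F9, the dimethyl ether F10 and the diketone fluoride F11.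
   - Ring D and end: SNAr of F11 with 17 gives the pentamer diketone F12, twofold oxidation gives the ring D diacetate F13, and K2CO3/MeI gives the permethylated pentamer F14. BBr3 cleaves all twelve methyl ethers to 21.

2. Step 13. The strongly nucleophilic trimethoxyphenoxide may attack the internal doubly activated ether carbons (C4 of rings A, B, C), causing chain scission and ether exchange, and the eight methyl ketones of the large fluoride may undergo aldol condensation on prolonged heating with base. The fallback is a convergent 2 + 3 union that attaches ring E to a monomer and makes the ring D–ring C ether last with a weaker, less basic phenoxide; it sets out from 8, 17 and 14 and comes back at 18. Phenol 8 is allylated (allyl bromide, K2CO3, acetone) to the allyl ether diol F15 and oxidised with Dess–Martin periodinane to the allyl ether diketone fluoride F16. SNAr with 17 gives the ring E–D allyl ether F17, and Pd(PPh3)4 with morpholine in THF removes the allyl group to give the ring E–D phenol F18. SNAr of F18 with the trimer fluoride 14 (K2CO3, DMF) gives 18.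

3. Step 3. The second metalation may be incomplete or misdirected: the lithium alkoxide aggregates, may steer the base to the position between the carbinol and the silyloxy group, and the dianion may lose LiF to an aryne if the temperature drifts. The fallback removes the dianion by protecting the carbinol; it sets out from 4 and comes back at 8. TBSCl/imidazole gives the silyl ether F19; s-BuLi/TMEDA at −78 °C followed by acetaldehyde gives the mono-protected diol F20; excess TBAF in THF removes both silyl groups to give 8.

**Further compounds**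

F1 | step 14 | 2-[4-fluoro-3,5-bis(1-hydroxyethyl)phenoxy]-5-methoxy-1,3-phenylene diacetate | COc1cc(OC(C)=O)c(Oc2cc(C(C)O)c(F)c(C(C)O)c2)c(OC(C)=O)c1
F2 | step 14 | 1,1'-[2-fluoro-5-(2,4,6-trimethoxyphenoxy)-1,3-phenylene]diethanol | COc1cc(OC)c(Oc2cc(C(C)O)c(F)c(C(C)O)c2)c(OC)c1
F3 | step 14 | 1,1'-[2-fluoro-5-(2,4,6-trimethoxyphenoxy)-1,3-phenylene]diethanone | COc1cc(OC)c(Oc2cc(C(C)=O)c(F)c(C(C)=O)c2)c(OC)c1
F4 | step 14 | trimer diol fluoride (ring A trimethoxy, ring B diacetyl, ring C bis(1-hydroxyethyl) fluoride) | COc1cc(OC)c(Oc2cc(C(C)=O)c(Oc3cc(C(C)O)c(F)c(C(C)O)c3)c(C(C)=O)c2)c(OC)c1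
F5 | step 14 | trimer ring B diacetate | COc1cc(OC)c(Oc2cc(OC(C)=O)c(Oc3cc(C(C)O)c(F)c(C(C)O)c3)c(OC(C)=O)c2)c(OC)c1
F6 | step 14 | trimer ring B dimethyl ether diol fluoride | COc1cc(OC)c(Oc2cc(OC)c(Oc3cc(C(C)O)c(F)c(C(C)O)c3)c(OC)c2)c(OC)c1
F7 | step 14 | trimer diketone fluoride (ring C diacetyl) | COc1cc(OC)c(Oc2cc(OC)c(Oc3cc(C(C)=O)c(F)c(C(C)=O)c3)c(OC)c2)c(OC)c1
F8 | step 14 | tetramer diol fluoride (ring C diacetyl, ring D bis(1-hydroxyethyl) fluoride) | COc1cc(OC)c(Oc2cc(OC)c(Oc3cc(C(C)=O)c(Oc4cc(C(C)O)c(F)c(C(C)O)c4)c(C(C)=O)c3)c(OC)c2)c(OC)c1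
F9 | step 14 | tetramer ring C diacetate | COc1cc(OC)c(Oc2cc(OC)c(Oc3cc(OC(C)=O)c(Oc4cc(C(C)O)c(F)c(C(C)O)c4)c(OC(C)=O)c3)c(OC)c2)c(OC)c1
F10 | step 14 | tetramer ring C dimethyl ether diol fluoride | COc1cc(OC)c(Oc2cc(OC)c(Oc3cc(OC)c(Oc4cc(C(C)O)c(F)c(C(C)O)c4)c(OC)c3)c(OC)c2)c(OC)c1
F11 | step 14 | tetramer diketone fluoride (ring D diacetyl) | COc1cc(OC)c(Oc2cc(OC)c(Oc3cc(OC)c(Oc4cc(C(C)=O)c(F)c(C(C)=O)c4)c(OC)c3)c(OC)c2)c(OC)c1
F12 | step 14 | pentamer diketone (ring D diacetyl, all other oxygens methylated) | COc1cc(OC)c(Oc2cc(OC)c(Oc3cc(OC)c(Oc4cc(C(C)=O)c(Oc5cc(OC)c(OC)c(OC)c5)c(C(C)=O)c4)c(OC)c3)c(OC)c2)c(OC)c1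
F13 | step 14 | pentamer ring D diacetate | COc1cc(OC)c(Oc2cc(OC)c(Oc3cc(OC)c(Oc4cc(OC(C)=O)c(Oc5cc(OC)c(OC)c(OC)c5)c(OC(C)=O)c4)c(OC)c3)c(OC)c2)c(OC)c1
F14 | step 14 | permethylated pentamer (dodecamethyl ether of 21) | COc1cc(OC)c(Oc2cc(OC)c(Oc3cc(OC)c(Oc4cc(OC)c(Oc5cc(OC)c(OC)c(OC)c5)c(OC)c4)c(OC)c3)c(OC)c2)c(OC)c1
F15 | step 13 | 1,1'-[5-(allyloxy)-2-fluoro-1,3-phenylene]diethanol | C=CCOc1cc(C(C)O)c(F)c(C(C)O)c1
F16 | step 13 | 1,1'-[5-(allyloxy)-2-fluoro-1,3-phenylene]diethanone | C=CCOc1cc(C(C)=O)c(F)c(C(C)=O)c1
F17 | step 13 | 1,1'-[5-(allyloxy)-2-(3,4,5-trimethoxyphenoxy)-1,3-phenylene]diethanone | COc1cc(Oc2c(C(C)=O)cc(OCC=C)cc2C(C)=O)cc(OC)c1OC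
F18 | step 13 | 1,1'-[5-hydroxy-2-(3,4,5-trimethoxyphenoxy)-1,3-phenylene]diethanone | COc1cc(Oc2c(C(C)=O)cc(O)cc2C(C)=O)cc(OC)c1OC
F19 | step 3 | tert-butyl{1-[2-fluoro-5-(triisopropylsilyloxy)phenyl]ethoxy}dimethylsilane | CC(O[Si](C)(C)C(C)(C)C)c1cc(O[Si](C(C)C)(C(C)C)C(C)C)ccc1F
F20 | step 3 | 1-{3-[1-(tert-butyldimethylsilyloxy)ethyl]-2-fluoro-5-(triisopropylsilyloxy)phenyl}ethanol | CC(O)c1cc(O[Si](C(C)C)(C(C)C)C(C)C)cc(C(C)O[Si](C)(C)C(C)(C)C)c1F
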